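**Retrosynthetic overview**

1. The route rests on the C6 oxygen and its surroundings: C6 lies between the ring-fusion carbon C5 and, through C7, the C8 carbinol; C5 is flanked by the gem-dimethyl carbon C4 and the quaternary C10. As a ketone, C6 makes C4=C5 an enone dienophile, so ring A (C10, C1, C2, C3, C4, C5) with a C1=C2 olefin added, fused to ring B, is a Diels–Alder bicycle.
2. Key disconnection: C5–C10 and C3–C4, by intramolecular Diels–Alder reaction of trienone 17 (diene C10(CH3)=C1–C2=C3, tether C9–C8–C7–C6). Rings A and B close together, cis-fused.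
3. Trienone 17 comes from terminal epoxide 11 and the dithiane of 3-methylbut-2-enal (C6–C7); the (E)-diene from methylalumination/iodination of a C10 alkyne and Stille vinylation; C9–C10 from alkynylalane opening (inversion) of a Sharpless epoxide that sets C8 and C9.
4. Geraniol supplies C7–C9 and C11–C17, with the (E)-C13=C14 olefin of the side chain already in place; its allylic carbon becomes the C15 acid at the end.
5. After the cycloaddition: hydrogenation of C1=C2, desilylation, C8–OH-directed reduction of C6, side-chain oxidation, C6 acetylation.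

Key step: step 12

Remark: labdane numbering is used for all compounds (C15 = carboxyl carbon, C20 = methyl on C10). In the target, H5, the C10 methyl, the C6 acetoxy group, the C8 methyl and the C9 chain lie on one face of ring B and the C8 hydroxyl on the other (5S,6S,8S,9S,10R). Dithiane 13 is assumed not to be a catalogue compound and is made in step 8.

**Route**

Step 1
Reactants: 1 geraniol
Product: 2 geranyl tert-butyldimethylsilyl ether
Conditions: TBSCl, imidazole, DMF, 0 °C → rt
Reagents that add atoms: tert-butyldimethylsilyl chloride, CC(C)(C)[Si](C)(C)Cl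
Why: Silyl ether formation masks the future C15 oxygen with a group that should survive the organoaluminium, organolithium and Lewis acid steps and fall to fluoride later; no stereocentre is involved.

Step 2
Reactants: 2 geranyl tert-butyldimethylsilyl ether
Product: 3 (2E,6E)-8-silyloxy-2,6-dimethylocta-2,6-dien-1-ol
Conditions: SeO2 (cat.), t-BuOOH, salicylic acid (cat.), CH2Cl2, rt
Reagents that add atoms: tert-butyl hydroperoxide, CC(C)(C)OO (oxygen atom, relayed through catalytic SeO2, O=[Se]=O)
Why: Riley-type allylic oxidation (ene reaction, then [2,3]-sigmatropic shift) should hydroxylate the (E)-methyl of the distal trisubstituted olefin, the other olefin being deactivated by its allylic oxygen, which gives the (E)-2-methyl allylic alcohol C7–C8=C9.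

Step 3
Reactants: 3 (2E,6E)-allylic alcohol
Product: 4 (2S,3S)-epoxy alcohol
Conditions: Ti(OiPr)4 (cat.), L-(+)-diethyl tartrate (cat.), t-BuOOH, 4 Å molecular sieves, CH2Cl2, −20 °C
Reagents that add atoms: tert-butyl hydroperoxide, CC(C)(C)OO
Why: Sharpless asymmetric epoxidation acts only on the allylic alcohol olefin and, with the L-(+)-tartrate, should give the (2S,3S)-epoxide, which fixes C8 and, after the inversion of step 4, C9.

Step 4
Reactants: 4 (2S,3S)-epoxy alcohol
Product: 6 (2R,3S)-alkyne diol, via silylalkyne diol 5 (not isolated)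
Conditions: Me3SiC≡CH, n-BuLi, toluene, 0 °C; Et2AlCl; then 4, 0 °C → rt; aqueous potassium sodium tartrate; then K2CO3, MeOH, rt
Reagents that add atoms: trimethylsilylacetylene, C#C[Si](C)(C)C
Why: Regioselective opening of a 2,3-epoxy alcohol by an alkynylalane, in which the reagent held on the C7 alkoxide should attack C9 because C8 is fully substituted, proceeds by SN2 with inversion at C9 and leaves C8 untouched, and methanolysis then removes the C-silyl group.

Step 5
Reactants: 6 (2R,3S)-alkyne diol
Product: 8 (E)-alkenyl iodide diol, via alkenylalane 7 (not isolated)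
Conditions: Me3Al, Cp2ZrCl2, CH2Cl2, 0 °C → rt; then I2, THF, −30 → 0 °C
Reagents that add atoms: trimethylaluminium, C[Al](C)C; iodine, II
Why: Negishi zirconium-catalysed carboalumination adds methyl and aluminium syn across the terminal alkyne with methyl on the internal carbon C10, and iodinolysis with retention should give the (E)-alkenyl iodide with C9 trans to iodine, the two hydroxyls being carried as aluminium alkoxides.

Step 6
Reactants: 8 (E)-alkenyl iodide diol
Product: 9 (E)-diene diol
Conditions: Bu3SnCH=CH2, PdCl2(MeCN)2 (cat.), DMF, rt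
Reagents that add atoms: tributyl(vinyl)stannane, C=C[Sn](CCCC)(CCCC)CCCC
Why: Stille coupling replaces iodine by vinyl with retention of olefin geometry and so completes the diene C10(CH3)=C1–C2=C3 with C9 on the outside of C10.

Step 7
Reactants: 9 (E)-diene diol
Product: 11 terminal epoxide, via primary tosylate 10 (not isolated)
Conditions: NaH, THF, 0 °C; then 1-(p-toluenesulfonyl)imidazole, 0 °C → rt
Reagents that add atoms: none
Why: Selective sulfonylation of the primary C7 hydroxyl followed by intramolecular Williamson displacement by the tertiary C8 alkoxide should give the 2,2-disubstituted oxirane with retention at C8, since the C8–O bond is never broken.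

Step 8
Reactants: 12 3-methylbut-2-enal
Product: 13 2-(2-methylprop-1-en-1-yl)-1,3-dithiane
Conditions: HS(CH2)3SH, BF3·OEt2 (cat.), CH2Cl2, −20 °C
Reagents that add atoms: propane-1,3-dithiol, SCCCS
Why: Lewis-acid-catalysed thioacetalisation gives the Corey–Seebach acyl anion precursor, and the β,β-disubstituted enal should resist conjugate addition of the thiol.

Step 9
Reactants: 11 terminal epoxide; 13 alkenyl dithiane
Product: 15 hydroxy dithiane, via lithiodithiane 14 (not isolated)
Conditions: 13, n-BuLi, THF, −30 °C; then 11, DMPU, −30 → 0 °C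
Reagents that add atoms: none
Why: In this Corey–Seebach umpolung the 2-lithio-2-alkenyl dithiane should attack the unsubstituted epoxide carbon C7 through its α-carbon, the γ-carbon being blocked by two methyls, which forms C6–C7 and releases the C8 tertiary alkoxide without touching C8 or C9.

Step 10
Reactants: 15 hydroxy dithiane
Product: 16 triethylsilyl ether
Conditions: TESOTf, 2,6-lutidine, CH2Cl2, −78 → 0 °C
Reagents that add atoms: triethylsilyl trifluoromethanesulfonate, CC[Si](CC)(CC)OS(=O)(=O)C(F)(F)F
Why: Silyl triflate silylation caps the hindered tertiary C8 hydroxyl so that the later β-oxy ketone can neither cleave by retro-aldol reaction nor form an aluminium alkoxide in the key step.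

Step 11
Reactants: 16 triethylsilyl ether
Product: 17 trienone
Conditions: MeI, CaCO3, MeCN/H2O (4:1), rt → 35 °C
Reagents that add atoms: water, O
Why: Alkylative dithiane hydrolysis (S-methylation, ring opening to an allyl-stabilised thionium ion, attack of water) should unveil the C6 ketone under buffered, non-oxidising conditions that spare the diene, the olefins and both silyl ethers.

Step 12
Reactants: 17 trienone
Product: 18 cis-fused octalone
Conditions: Me2AlCl (1.2 equiv), CH2Cl2 (high dilution), −78 → −20 °C; cold aqueous potassium sodium tartrate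
Reagents that add atoms: none
Why: Me2AlCl binds the C6 carbonyl of the s-cis enone and lowers its LUMO, and the diene C10=C1–C2=C3 then adds across C4=C5 in a concerted but asynchronous intramolecular Diels–Alder reaction in which the unhindered C3 terminus bonds to the gem-dimethyl carbon C4 ahead of C10–C5; the closest known reaction type is the Lewis-acid-promoted cyclisation of 1,7,9-decatrien-3-ones to cis-fused octalones. Ring A (C10, C1, C2, C3, C4, C5) is the cyclohexene created by the two new bonds, and ring B (C5 to C10) is closed as a six-membered ring by the C5–C10 bond across the four-atom tether C6–C7–C8–C9. The cis relation of H5 and the C10 methyl follows from the endo placement of the tether carbonyl together with the (E) diene geometry, which holds C9 on the outside of the C10 terminus. The sense of C5 and C10 relative to C8 and C9 is set by a chair-shaped tether in which the C8 methyl is equatorial and the C8 silyloxy group axial, because the axial site on C8 is syn to C1–H of the diene; this puts the C9 chain trans-diaxial to that oxygen and anti to C1. The step needs endo over exo selectivity and one diene face: the exo chair would press C8 against the inside methyl on C10, a boat tether is excluded by the flagpole clash at quaternary C8, and the low temperature allowed by the Lewis acid should let the equatorial preference of the C8 methyl decide the face.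

Step 13
Reactants: 18 cis-fused octalone
Product: 19 saturated cis-decalone
Conditions: H2 (3 atm), RhCl(PPh3)3 (cat.), benzene, rt
Reagents that add atoms: none
Why: Homogeneous hydrogenation with chlorotris(triphenylphosphine)rhodium should saturate the cis-disubstituted C1=C2 olefin and leave the trisubstituted C13=C14 olefin, the ketone and the silyl ethers untouched; no stereocentre is formed.

Step 14
Reactants: 19 saturated cis-decalone
Product: 20 keto diol
Conditions: HF·pyridine, pyridine, THF, 0 °C → rt
Reagents that add atoms: none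
Why: Fluoride-driven desilylation removes the tertiary triethylsilyl and the primary tert-butyldimethylsilyl ether in one operation under buffered, non-basic conditions, so the β-hydroxy ketone should neither cleave by retro-aldol reaction nor epimerise at C5.

Step 15
Reactants: 20 keto diol
Product: 21 triol
Conditions: Me4NBH(OAc)3, MeCN/AcOH (1:1), −25 → 0 °C
Reagents that add atoms: none
Why: In this Evans–Saksena reduction the C8 hydroxyl exchanges onto boron and the alkoxy(diacetoxy)borohydride delivers hydride within the molecule to the face of C6 syn to the C8 oxygen, so the new C6 hydroxyl should come out anti to the C8 hydroxyl (6S).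

Step 16
Reactants: 21 triol
Product: 23 dihydroxy acid, via enal 22 (not isolated)
Conditions: MnO2, CH2Cl2, rt; filter; then NaClO2, NaH2PO4, 2-methylbut-2-ene, t-BuOH/H2O, 0 °C → rt
Reagents that add atoms: sodium chlorite, [Na+].[O-]Cl=O
Why: MnO2 oxidises only the allylic primary alcohol, and Pinnick oxidation of the (E)-enal with a hypochlorite scavenger should give the (E)-3-methyl-2-enoic acid without touching the secondary and tertiary hydroxyls or the olefin geometry.

Step 17
Reactants: 23 dihydroxy acid
Product: 24 target acid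
Conditions: Ac2O, pyridine, DMAP (cat.), CH2Cl2, 0 °C → rt; then H2O
Reagents that add atoms: acetic anhydride, CC(=O)OC(C)=O
Why: DMAP-catalysed acetylation should esterify only the secondary C6 hydroxyl, the tertiary C8 hydroxyl being too hindered, and the aqueous finish hydrolyses any mixed anhydride formed at the carboxyl group.

**Compound list**

1 | geraniol, (2E)-3,7-dimethylocta-2,6-dien-1-ol | CC(C)=CCC/C(C)=C/CO | starting material
2 | tert-butyl{[(2E)-3,7-dimethylocta-2,6-dien-1-yl]oxy}dimethylsilane | CC(C)=CCC/C(C)=C/CO[Si](C)(C)C(C)(C)C | intermediate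
3 | (2E,6E)-8-[(tert-butyldimethylsilyl)oxy]-2,6-dimethylocta-2,6-dien-1-ol | OC/C(C)=C/CC/C(C)=C/CO[Si](C)(C)C(C)(C)C | intermediate
4 | [(2S,3S)-3-{(3E)-5-[(tert-butyldimethylsilyl)oxy]-3-methylpent-3-en-1-yl}-2-methyloxiran-2-yl]methanol | OC[C@]1(C)O[C@H]1CC/C(C)=C/CO[Si](C)(C)C(C)(C)C | intermediate
5 | (2R,3S,6E)-8-[(tert-butyldimethylsilyl)oxy]-2,6-dimethyl-3-[(trimethylsilyl)ethynyl]oct-6-ene-1,2-diol | OC[C@](C)(O)[C@@H](CC/C(C)=C/CO[Si](C)(C)C(C)(C)C)C#C[Si](C)(C)C | intermediate
6 | (2R,3S,6E)-8-[(tert-butyldimethylsilyl)oxy]-3-ethynyl-2,6-dimethyloct-6-ene-1,2-diol | OC[C@](C)(O)[C@@H](CC/C(C)=C/CO[Si](C)(C)C(C)(C)C)C#C | intermediate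
7 | (E)-alkenyl(dimethyl)alane from 6: methyl on C10, AlMe2 on C1 trans to C9, both oxygens as O–AlMe2 | C[Al](C)OC[C@](C)(O[Al](C)C)[C@@H](CC/C(C)=C/CO[Si](C)(C)C(C)(C)C)/C(C)=C/[Al](C)C | intermediate
8 | (2R,3S,6E)-8-[(tert-butyldimethylsilyl)oxy]-3-[(1E)-1-iodoprop-1-en-2-yl]-2,6-dimethyloct-6-ene-1,2-diol | OC[C@](C)(O)[C@@H](CC/C(C)=C/CO[Si](C)(C)C(C)(C)C)/C(C)=C/I | intermediate
9 | (2R,3S,6E)-8-[(tert-butyldimethylsilyl)oxy]-2,6-dimethyl-3-[(2E)-penta-2,4-dien-2-yl]oct-6-ene-1,2-diol | OC[C@](C)(O)[C@@H](CC/C(C)=C/CO[Si](C)(C)C(C)(C)C)/C(C)=C/C=C | intermediate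
10 | primary 4-methylbenzenesulfonate of 9 (tosyl on the C7 oxygen) | Cc1ccc(cc1)S(=O)(=O)OC[C@](C)(O)[C@@H](CC/C(C)=C/CO[Si](C)(C)C(C)(C)C)/C(C)=C/C=C | intermediate
11 | tert-butyl{[(2E,6S,7E)-3,7-dimethyl-6-[(2R)-2-methyloxiran-2-yl]deca-2,7,9-trien-1-yl]oxy}dimethylsilane | C1O[C@]1(C)[C@@H](CC/C(C)=C/CO[Si](C)(C)C(C)(C)C)/C(C)=C/C=C | intermediate
12 | 3-methylbut-2-enal | CC(C)=CC=O | starting material
13 | 2-(2-methylprop-1-en-1-yl)-1,3-dithiane | CC(C)=CC1SCCCS1 | intermediate
14 | 2-lithio-2-(2-methylprop-1-en-1-yl)-1,3-dithiane | [Li]C1(C=C(C)C)SCCCS1 | intermediate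
15 | (2S,3S,6E)-8-[(tert-butyldimethylsilyl)oxy]-2,6-dimethyl-1-[2-(2-methylprop-1-en-1-yl)-1,3-dithian-2-yl]-3-[(2E)-penta-2,4-dien-2-yl]oct-6-en-2-ol | CC(C)=CC1(C[C@](C)(O)[C@@H](CC/C(C)=C/CO[Si](C)(C)C(C)(C)C)/C(C)=C/C=C)SCCCS1 | intermediate
16 | triethylsilyl ether of 15 at the tertiary C8 oxygen | CC(C)=CC1(C[C@](C)(O[Si](CC)(CC)CC)[C@@H](CC/C(C)=C/CO[Si](C)(C)C(C)(C)C)/C(C)=C/C=C)SCCCS1 | intermediate
17 | (6S,7S,8E)-7-{(3E)-5-[(tert-butyldimethylsilyl)oxy]-3-methylpent-3-en-1-yl}-2,6,8-trimethyl-6-[(triethylsilyl)oxy]undeca-2,8,10-trien-4-one | CC(C)=CC(=O)C[C@](C)(O[Si](CC)(CC)CC)[C@@H](CC/C(C)=C/CO[Si](C)(C)C(C)(C)C)/C(C)=C/C=C | intermediate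
18 | cis-fused octalone; labdane numbering: 6-oxo, C1=C2, (13E), 8-OSiEt3, 15-OSi(t-Bu)Me2, (5S,8S,9S,10S), H5 cis to the C10 methyl | O=C1C[C@](C)(O[Si](CC)(CC)CC)[C@@H](CC/C(C)=C/CO[Si](C)(C)C(C)(C)C)[C@]2(C)C=CCC(C)(C)[C@H]12 | intermediate
19 | saturated cis-decalone; labdane numbering: 6-oxo, (13E), 8-OSiEt3, 15-OSi(t-Bu)Me2, (5S,8S,9S,10S) | O=C1C[C@](C)(O[Si](CC)(CC)CC)[C@@H](CC/C(C)=C/CO[Si](C)(C)C(C)(C)C)[C@]2(C)CCCC(C)(C)[C@H]12 | intermediate
20 | keto diol; labdane numbering: 8,15-dihydroxy-6-oxo, (13E), (5S,8S,9S,10S) | O=C1C[C@](C)(O)[C@@H](CC/C(C)=C/CO)[C@]2(C)CCCC(C)(C)[C@H]12 | intermediate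
21 | triol; labdane numbering: 6,8,15-trihydroxy, (13E), (5S,6S,8S,9S,10R), C6–OH anti to C8–OH | O[C@H]1C[C@](C)(O)[C@@H](CC/C(C)=C/CO)[C@]2(C)CCCC(C)(C)[C@H]12 | intermediate
22 | (2E)-5-[(1S,2S,4S,4aS,8aR)-2,4-dihydroxy-2,5,5,8a-tetramethyldecahydronaphthalen-1-yl]-3-methylpent-2-enal | O[C@H]1C[C@](C)(O)[C@@H](CC/C(C)=C/C=O)[C@]2(C)CCCC(C)(C)[C@H]12 | intermediate
23 | (2E)-5-[(1S,2S,4S,4aS,8aR)-2,4-dihydroxy-2,5,5,8a-tetramethyldecahydronaphthalen-1-yl]-3-methylpent-2-enoic acid | O[C@H]1C[C@](C)(O)[C@@H](CC/C(C)=C/C(=O)O)[C@]2(C)CCCC(C)(C)[C@H]12 | intermediate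
24 | (2E)-5-[(1S,2S,4S,4aS,8aR)-4-(acetyloxy)-2-hydroxy-2,5,5,8a-tetramethyldecahydronaphthalen-1-yl]-3-methylpent-2-enoic acid | CC(=O)O[C@H]1C[C@](C)(O)[C@@H](CC/C(C)=C/C(=O)O)[C@]2(C)CCCC(C)(C)[C@H]12 | target

**Step count and risks**

Total step count: 17. Longest linear sequence: 16 steps (steps 1–7 and 9–17, from geraniol); step 8 is a one-step side branch.

Steps most likely to fail:

1. Step 12. The cycloaddition may be slow because both bond-forming termini are fully substituted and the diene carries an inside methyl. On warming, Lewis-acid-induced loss of triethylsilanol from the β-silyloxy ketone could then compete. The second weakness is leakage to the other diene face: the desired chair forces the C9 chain axial beside the C10 methyl, and the competing chair (C8 methyl axial, C9 chain equatorial) is estimated to lie close in energy, so the face preference is not secure. Fallback, an ionic Diels–Alder reaction that sets out from 17 and returns at 20: 17 is treated with 1,2-bis(trimethylsilyloxy)ethane and TMSOTf in CH2Cl2 at −78 °C. Ketalisation passes through the 2-alkenyl-1,3-dioxolan-2-ylium ion, a much stronger dienophile than the aluminium-bound enone, and the same two bonds should form at the lowest temperature to give the dioxolane cycloadduct F1. Hydrogenation as in step 13 gives the saturated dioxolane F2, and aqueous HF in MeCN removes the dioxolane and both silyl ethers to reach 20.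

2. Step 4. The alane is a Lewis acid and the epoxide is trisubstituted, so ionisation at the tertiary carbon C8 could lead to attack at the wrong carbon or to a semipinacol-type shift, with loss of the C9 stereocentre. Fallback, which sets out from 4 and returns at 6: the primary hydroxyl of 4 is capped as the 1-ethoxyethyl ether F3 (ethyl vinyl ether, PPTS, CH2Cl2), which also shuts off Payne rearrangement. LiC≡CH·H2NCH2CH2NH2 in DMSO then opens the epoxide by SN2 attack at the less substituted carbon C9 without any Lewis acid, giving the alkynyl carbinol F4 with inversion at C9. PPTS in MeOH removes the acetal and returns 6.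

3. Step 13. Hydrogenation of the ring olefin next to quaternary C10 may be slow, and on forcing the side-chain olefin could begin to be reduced or to migrate. Fallback, which sets out from 18 and returns at 20: the triethylsilyl ether alone is removed with PPTS in MeOH at 0 °C to give the hydroxy octalone F5. Hydroxyl-directed hydrogenation with [Rh(nbd)(dppb)]BF4 under H2 in CH2Cl2, in which the axial C8 hydroxyl binds rhodium and passes it only to the nearby C1=C2 olefin, gives the hydroxy decalone F6. HF·pyridine then removes the primary silyl ether and rejoins the route at 20.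

Further compounds
F1 | step 12 | ethylene ketal (1,3-dioxolane at C6) of cycloadduct 18 | C12(OCCO1)C[C@](C)(O[Si](CC)(CC)CC)[C@@H](CC/C(C)=C/CO[Si](C)(C)C(C)(C)C)[C@]3(C)C=CCC(C)(C)[C@H]23
F2 | step 12 | ethylene ketal (1,3-dioxolane at C6) of saturated decalone 19 | C12(OCCO1)C[C@](C)(O[Si](CC)(CC)CC)[C@@H](CC/C(C)=C/CO[Si](C)(C)C(C)(C)C)[C@]3(C)CCCC(C)(C)[C@H]23
F3 | step 4 | 1-ethoxyethyl ether of epoxy alcohol 4 | CCOC(C)OC[C@]1(C)O[C@H]1CC/C(C)=C/CO[Si](C)(C)C(C)(C)C
F4 | step 4 | 1-O-(1-ethoxyethyl) ether of alkyne diol 6 | CCOC(C)OC[C@](C)(O)[C@@H](CC/C(C)=C/CO[Si](C)(C)C(C)(C)C)C#C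
F5 | step 13 | 8-hydroxy octalone (18 without the triethylsilyl group) | O=C1C[C@](C)(O)[C@@H](CC/C(C)=C/CO[Si](C)(C)C(C)(C)C)[C@]2(C)C=CCC(C)(C)[C@H]12
F6 | step 13 | 8-hydroxy decalone (19 without the triethylsilyl group) | O=C1C[C@](C)(O)[C@@H](CC/C(C)=C/CO[Si](C)(C)C(C)(C)C)[C@]2(C)CCCC(C)(C)[C@H]12
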